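The runs were computed with constants of no real substance; the scatter is artificial.

The pitfall is to read a rate from one stretch of a run and carry it forward as a constant.

| flask | starting material | partner | remark | time |
|---|---|---|---|---|
| south-east | 0.0037 M | 0.022 M | run made earlier |  |
| north-west | 0.070 M | 0.022 M | run made earlier |  |
| west | 0.020 M | 0.0098 M | run made earlier |  |
| autumn | 0.012 M | 0.00600 M |  | 30 min |
| summer | 0.080 M | 0.0220 M |  | 30 min |
| spring | 0.080 M | 0.00600 M |  | 30 min |
| dusk | 0.0060 M | 0.0220 M |  | 30 min |
| noon | 0.020 M | 0.0220 M |  | 30 min |

- south-east (time / min: open intermediate / %, product / %): 1.33: 21.2, 0; 3.00: 40.5, 0.5; 6.00: 63.3, 1.9; 15.0: 80.3, 12.0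
- north-west (time / min: open intermediate / %, product / %): 4.00: 49.5, 0.6; 8.00: 71.4, 2.8; 12.0: 78.8, 6.7; 15.0: 79.3, 8.8
- west (time / min: open intermediate / %, product / %): 2.00: 29.3, 0.4; 5.00: 57.9, 0.6; 10.0: 79.7, 1.8; 15.0: 86.4, 5.3

(readings scatter by 0.3 percentage points)

- the analysis behind the earlier runs scatters by 0.3 percentage points, standard deviation
- a reading or a percentage of product counts all its forms, free or not

- ranking by amount of open intermediate, in percent of the starting material charged, from high to low, at 30 min (autumn / summer / spring / dusk / noon)
- the same order at 2.0 h (autumn / summer / spring / dusk / noon)
- the amount of open intermediate, in percent of the starting material charged of the flask you put first, at 30 min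
- the amount of open intermediate, in percent of the starting material charged of the flask you put last, at 30 min

In the south-east run, from 6.00 min to 15.0 min, the product gained per minute divided by the mean open intermediate reads 0.0156 min⁻¹. This is the loss rate, a pseudo-first-order coefficient for the open intermediate, read over that stretch and carrying the scatter of the readings. From 3.00 min to 6.00 min the same reading gives 0.00899 min⁻¹, so the later reading stands higher than the earlier one.

Dusk has the south-east partner charge, with 0.0060 M of starting material against 0.0037 M, so we borrow the south-east state at 15.0 min. Taking everything not yet product as open intermediate and holding the loss rate constant, our own reckoning for dusk at 30 min is 69.6%. Since the later reading of the loss rate is higher than the earlier one, we expect dusk to fall below that.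

The forecast ranks spring > autumn > summer > noon > dusk at 30 min and spring > summer > autumn > noon > dusk at 2.0 h, with 89% first and 72% last, a higher low than ours, holding that “dilute, partner-rich flasks lose intermediate fastest”.

The simulation gives spring > autumn > summer > noon > dusk at 30 min and spring > summer > autumn > noon > dusk at 2.0 h, with spring at 92.6% and dusk at 64.9%.

    starting material → open intermediate (k = 0.00290 s⁻¹)
    partner → second intermediate (k = 0.00150 s⁻¹)
    open intermediate + second intermediate → product (k = 0.0190 M⁻¹ s⁻¹)
    starting material + product ⇌ idle adduct, settled at all times (K = 450 M⁻¹)

Dusk lies 4.7 percentage points under our figure, and its second intermediate grew from 0.0156 M at 15.0 min to 0.0185 M at 30.0 min. Over that stretch the loss rate of dusk is 0.0202 min⁻¹, higher than the 0.0156 min⁻¹ of the south-east run. Carried on from 30 min to 80 min, this dusk loss rate gives 23.6%, and dusk read at 80 min holds 23.8%.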